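A one-step world has one rate constant and one yield, but this flask has two paths out of the substrate. On the first, substrate binds free catalyst to give catalyst intermediate A, partner adds to give catalyst intermediate B, that turns into catalyst intermediate C, and catalyst intermediate C releases target and free catalyst. On the second, two substrate join to homo dimer with no catalyst.

| flask | substrate | partner | free catalyst | temperature | time | remark |
|---|---|---|---|---|---|---|
| green | 10 mM | 1.30 equiv | 0.1 mol% | 40 °C | 12 s | everything together at the start |
| amber | 10 mM | 1.30 equiv (fed, over 5.0 s) | 0.1 mol% | 40 °C | 12 s | all else is in the flask from the start; the feed brings no volume worth counting |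
| red | 10 mM | 1.30 equiv (fed, over 5.0 s) | 0.1 mol% |  | 12 s | the addition at 0 °C, then warmed to 40 °C; the feed brings no volume worth counting |
| grey | 10 mM (fed, over 5.0 s) | 1.30 equiv | 0.1 mol% | 40 °C | 12 s | all else is in the flask from the start; the feed brings no volume worth counting |

* the flask with the highest amount of target, in percent of the substrate charged ("all alike" if they lie within 1.5 percentage points) (green / amber / red / grey / all alike)
* final target, as a percentage of the substrate charged, in green
* final target, as a percentage of the substrate charged, in amber
* final target, as a percentage of the substrate charged, in red
* final target, as a percentage of the substrate charged, in grey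

- percentages count the substrate that a species holds: one homo dimer counts as two
- for a step with 2 of a species take k times the square, and two of it per event
- constants are those at 40 °C; use the activation energies and enthalpies for any other temperature

    substrate + free catalyst ⇌ catalyst intermediate A (K1 = 2900 M⁻¹, k1 = 23300 M⁻¹ s⁻¹, Ea1 = 16.0 kJ mol⁻¹, ΔH1 = −27.0 kJ mol⁻¹)
    partner + catalyst intermediate A ⇌ catalyst intermediate B (K2 = 26.4 M⁻¹, k2 = 29000 M⁻¹ s⁻¹, Ea2 = 10.0 kJ mol⁻¹, ΔH2 = −68.0 kJ mol⁻¹)
    catalyst intermediate B ⇌ catalyst intermediate C (K3 = 1.0, k3 = 211 s⁻¹, Ea3 = 53.0 kJ mol⁻¹, ΔH3 = −26.0 kJ mol⁻¹)
    catalyst intermediate C ⇌ free catalyst + target (K4 = 0.12 M, k4 = 1260 s⁻¹, Ea4 = 55.0 kJ mol⁻¹, ΔH4 = −84.0 kJ mol⁻¹)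
    2 substrate → homo dimer (k5 = 25.6 M⁻¹ s⁻¹, Ea5 = 45.0 kJ mol⁻¹)
    (constants at 40 °C)

Both paths draw on the same substrate, so the end state is a split between target and homo dimer. Two colleagues disagree about that split.

The first holds a clock view: the cycle is a machine of fixed speed, and target is speed times time. Catalyst intermediate C goes back at the same rate constant as catalyst intermediate B goes forward, 211 s⁻¹, and goes on at 1260 s⁻¹, so catalyst intermediate B passes through at 181 s⁻¹. At the start of green, substrate binding stands at 29 and partner binding at 0.34, so catalyst intermediate A is the resting state and a share of the bound catalyst sits as catalyst intermediate B. That gives a turnover frequency f of 46.2 s⁻¹. On 0.0100 mM of catalyst the cycle's rate v is 0.462 mM s⁻¹, and over 12 s the clock promises 55.4% target in green.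

The second holds a race view. Substrate goes to homo dimer at 5.12 mM s⁻¹ at the start, about ten times the rate of the cycle, with a first half-life by that step of 1.95 s, far shorter than the run.

My own reckoning follows the race. Call S* the substrate concentration at which the two paths draw equally, so S* is the square root of v over twice the dimer rate constant: 3.00 mM for green. With v held at that figure, substrate above S* goes mostly to homo dimer, and substrate below it mostly to target. The crossover share φ, S* divided by the substrate charged, is then my estimate of the end share of target: 30.0% in green.

In amber I take the partner at about half its charge during the feed, which gives a turnover frequency of 26.5 s⁻¹ and φ of 22.7%. In grey the substrate arrives at 2.00 mM s⁻¹, less than green's opening dimer rate, so I place grey above green. For red I have no figure.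

The forecast sides with the race but sets green lower than my φ: 23.5% for green, 18.5% for amber, 19% for red, 26% for grey, and grey highest. Its words are “target is capped near a quarter and feeding substrate helps modestly by keeping its concentration down”.

The run gives 22.4% in green, 17.5% in amber, 18.6% in red and 24.8% in grey, so grey stands highest, as the forecast said, and green lies far below the clock's 55.4%. On my reckoning, with v held at its figure, the clock view has its region where the substrate charged lies below S*, whereas green's 10 mM lies above its 3.00 mM. For the forecast's amber figure to fail, the free catalyst would have to change: amber's answer has moved by 5 points at 0.066 mol% or 0.14 mol%. Amber's φ of 22.7% is an estimated end share: at 12.0 s amber holds 17.5% with 6.7% of its substrate left, and at 120 s it holds 23.3%.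

For the neighbour of amber with 0.17 mol% of free catalyst, all else held, S* goes with the root of the catalyst, so φ becomes 29.6%. The computed flask holds 25.4% at 12.0 s, with 3.6% of its substrate left.

The numbers of this flask are those of an exercise; the result is computed.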